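**Retrosynthetic overview**
- The ketone is unmasked last from a secondary nitro group (Nef), so the nitro carbon serves as a hexanoyl‑anion carbon.
- Key C–C bond (future C=O carbon to its α‑CH2): the nitronate of 1‑nitrohexane adds to the π‑allyl‑Pd species from butadiene monoepoxide, giving an (E)‑allylic alcohol, then its carbonate.
- Tetrahydropyridine (formed first): Ir‑catalysed branched allylic amination of that carbonate by a D‑allylglycine‑derived β‑amino amide sets C‑17; C‑13 comes from the amino acid via Arndt–Eistert; RCM closes the ring.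
- 13‑Membered ring (formed second): N‑alkylation with N‑Boc‑3‑aminopropanal, then intramolecular reductive amination of the unmasked 4‑amidobutanal closes the N5–C6 bond.

Assumption: the nitro‑bearing carbon (later the ketone carbon) is carried as a ~1:1 mixture of configurations and is left without a stereo label; the ligand sense in step 5 is taken as the usual one for (E)‑alkyl allyl carbonates and would be confirmed on a model, since the antipodal ligand gives the C‑6 epimer.

**Step 1**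
Reactants: 1 1‑nitrohexane; 2 2‑vinyloxirane (butadiene monoepoxide, racemic)
Product: 3 (2E)‑5‑nitrodec‑2‑en‑1‑ol
Conditions: Pd(PPh3)4 (3 mol %), 1 (3 equiv), THF, 0 °C → rt
Reagents that add atoms: none
Why: Tsuji–Trost allylic alkylation under neutral conditions: Pd(0) opens the vinyl epoxide to a π‑allyl‑Pd alkoxide that deprotonates the nitroalkane, and the nitronate (a hexanoyl‑anion equivalent) attacks the distal allyl terminus to give the (E)‑1,4‑adduct, joining the future carbonyl carbon to an electrophilic allylic carbon with reversed polarity.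

**Step 2**
Reactants: 3 (2E)‑5‑nitrodec‑2‑en‑1‑ol
Product: 4 methyl (2E)‑5‑nitrodec‑2‑en‑1‑yl carbonate
Conditions: ClCO2Me, pyridine, CH2Cl2, 0 °C
Reagents that add atoms: methyl chloroformate COC(=O)Cl
Why: Pyridine‑mediated O‑acylation turns the allylic alcohol into the carbonate leaving group needed for Ir‑catalysed allylic substitution.

**Step 3**
Reactants: 5 Fmoc‑D‑allylglycine, (2R)‑2‑{[(9H‑fluoren‑9‑ylmethoxy)carbonyl]amino}pent‑4‑enoic acid
Product: 7 (9H‑fluoren‑9‑yl)methyl N‑[(3R)‑1‑diazo‑2‑oxohex‑5‑en‑3‑yl]carbamate, via mixed anhydride 6 (not isolated)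
Conditions: i‑BuOCOCl, N‑methylmorpholine, THF, −15 °C; then CH2N2, Et2O, 0 °C → rt
Reagents that add atoms: diazomethane C=[N+]=[N-]
Why: First half of an Arndt–Eistert homologation: the mixed carbonic anhydride acylates diazomethane to the α‑diazoketone without touching the stereocentre.

**Step 4**
Reactants: 7 the diazoketone; 8 4,4‑dimethoxybutan‑1‑amine
Product: 11 (3R)‑3‑amino‑N‑(4,4‑dimethoxybutyl)hex‑5‑enamide, via ketene 9 (not isolated), via Fmoc amide 10 (not isolated)
Conditions: PhCO2Ag (10 mol %), 8 (1.1 equiv), 1,4‑dioxane, ultrasound, rt; then piperidine, rt (same flask)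
Reagents that add atoms: none
Why: Silver‑catalysed Wolff rearrangement proceeds with retention at the migrating stereocentre and the ketene is trapped by amine 8 to give the β‑amino amide directly; piperidine then removes Fmoc by E1cB without acid, so the acetal survives.

**Step 5**
Reactants: 4 methyl (2E)‑5‑nitrodec‑2‑en‑1‑yl carbonate; 11 (3R)‑3‑amino‑N‑(4,4‑dimethoxybutyl)hex‑5‑enamide
Product: 12 (3R)‑N‑(4,4‑dimethoxybutyl)‑3‑{[(3S)‑5‑nitrodec‑1‑en‑3‑yl]amino}hex‑5‑enamide
Conditions: [Ir(cod)Cl]2 (2 mol %), (Ra,Rc,Rc)‑binaphthol N,N‑bis(1‑phenylethyl)phosphoramidite (4 mol %), n‑PrNH2 pre‑activation, THF, 40 °C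
Reagents that add atoms: none
Why: Ir‑catalysed asymmetric allylic amination (Hartwig–Helmchen type): the cyclometalated Ir‑phosphoramidite ionises the linear carbonate and the α‑branched primary amine attacks the substituted allyl terminus, giving the branched amine with catalyst‑controlled (S) configuration at the new N–CH(vinyl) centre while the (R) centre of 11 is untouched.

**Step 6**
Reactants: 12 the diene amine
Product: 15 N‑(4,4‑dimethoxybutyl)‑2‑[(2R,6S)‑6‑(2‑nitroheptyl)‑1,2,3,6‑tetrahydropyridin‑2‑yl]acetamide, via diene ammonium tosylate 13 (not isolated), via cyclic ammonium tosylate 14 (not isolated)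
Conditions: TsOH (anhydrous, 1.0 equiv), Hoveyda–Grubbs II (5 mol %), CH2Cl2, 40 °C; then aq. NaHCO3
Reagents that add atoms: none
Why: Ring‑closing metathesis of the vinyl and allyl arms forms the tetrahydropyridine with its cis ring alkene, protonation keeps the amine off ruthenium, and the two pre‑set stereocentres make the ring 2,6‑trans.

**Step 7**
Reactants: 15 the tetrahydropyridine; 16 tert‑butyl (3‑oxopropyl)carbamate
Product: 18 tert‑butyl N‑{3‑[(2R,6S)‑2‑{2‑[(4,4‑dimethoxybutyl)amino]‑2‑oxoethyl}‑6‑(2‑nitroheptyl)‑3,6‑dihydropyridin‑1(2H)‑yl]propyl}carbamate, via iminium acetate 17 (not isolated)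
Conditions: 16 (1.5 equiv), NaBH(OAc)3, AcOH, ClCH2CH2Cl, rt
Reagents that add atoms: none
Why: Reductive amination (Abdel‑Magid conditions): the unhindered aldehyde forms an iminium ion with the ring NH that NaBH(OAc)3 reduces under weakly acidic conditions in which the acidic α‑nitro C–H, the acetal and the Boc group are inert.

**Step 8**
Reactants: 18 the Boc‑amino acetal
Product: 21 (13R,17S)‑17‑(2‑nitroheptyl)‑1,5,10‑triazabicyclo[11.4.0]heptadec‑15‑en‑11‑one, via amino aldehyde 19 (not isolated), via macrocyclic imine 20 (not isolated)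
Conditions: 3 M aq. HCl–THF (1:1), rt; evaporate; then MeOH (1 mM), NaOAc (pH 6), 2‑picoline–borane, rt
Reagents that add atoms: none
Why: Aqueous acid removes the Boc group and unmasks the acetal, and at pH 6 and high dilution the primary amine condenses with the aldehyde to the 13‑membered imine that the borane reduces (Borch‑type intramolecular reductive amination), leaving both stereocentres untouched.

**Step 9**
Reactants: 21 the nitro macrocycle
Product: 25 (13R,17S)‑17‑(2‑oxoheptyl)‑1,5,10‑triazabicyclo[11.4.0]heptadec‑15‑en‑11‑one, via sodium nitronate 22 (not isolated), via oxime 23 (not isolated), via ketimine 24 (not isolated)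
Conditions: NaOMe, MeOH, 0 °C; then aq. TiCl3, NH4OAc (pH 5–6), rt
Reagents that add atoms: water O
Why: Nef reaction in McMurry's reductive TiCl3 variant: the nitronate is reduced through the oxime to the ketimine, which hydrolyses at buffered pH to the ketone under conditions mild enough to avoid retro‑Mannich epimerisation of the new β‑amino ketone.

**Compound list**
1 | 1‑nitrohexane | CCCCCC[N+](=O)[O-] | starting material
2 | 2‑vinyloxirane (butadiene monoepoxide, racemic) | C=CC1CO1 | starting material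
3 | (2E)‑5‑nitrodec‑2‑en‑1‑ol | CCCCCC([N+](=O)[O-])C/C=C/CO | intermediate
4 | methyl (2E)‑5‑nitrodec‑2‑en‑1‑yl carbonate | CCCCCC([N+](=O)[O-])C/C=C/COC(=O)OC | intermediate
5 | Fmoc‑D‑allylglycine, (2R)‑2‑{[(9H‑fluoren‑9‑ylmethoxy)carbonyl]amino}pent‑4‑enoic acid | C=CC[C@@H](NC(=O)OCC1c2ccccc2-c2ccccc21)C(=O)O | starting material
6 | mixed anhydride of 5 with isobutyl carbonic acid | C=CC[C@@H](NC(=O)OCC1c2ccccc2-c2ccccc21)C(=O)OC(=O)OCC(C)C | intermediate
7 | (9H‑fluoren‑9‑yl)methyl N‑[(3R)‑1‑diazo‑2‑oxohex‑5‑en‑3‑yl]carbamate | C=CC[C@@H](NC(=O)OCC1c2ccccc2-c2ccccc21)C(=O)C=[N+]=[N-] | intermediate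
8 | 4,4‑dimethoxybutan‑1‑amine | COC(OC)CCCN | starting material
9 | ketene, (9H‑fluoren‑9‑yl)methyl N‑[(3R)‑1‑oxohexa‑1,5‑dien‑3‑yl]carbamate | C=CC[C@@H](NC(=O)OCC1c2ccccc2-c2ccccc21)C=C=O | intermediate
10 | (9H‑fluoren‑9‑yl)methyl N‑[(4R)‑6‑[(4,4‑dimethoxybutyl)amino]‑6‑oxohex‑1‑en‑4‑yl]carbamate | C=CC[C@@H](NC(=O)OCC1c2ccccc2-c2ccccc21)CC(=O)NCCCC(OC)OC | intermediate
11 | (3R)‑3‑amino‑N‑(4,4‑dimethoxybutyl)hex‑5‑enamide | C=CC[C@@H](N)CC(=O)NCCCC(OC)OC | intermediate
12 | (3R)‑N‑(4,4‑dimethoxybutyl)‑3‑{[(3S)‑5‑nitrodec‑1‑en‑3‑yl]amino}hex‑5‑enamide | CCCCCC([N+](=O)[O-])C[C@@H](C=C)N[C@H](CC=C)CC(=O)NCCCC(OC)OC | intermediate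
13 | N‑protonated 12 as its p‑toluenesulfonate | CCCCCC([N+](=O)[O-])C[C@@H](C=C)[NH2+][C@H](CC=C)CC(=O)NCCCC(OC)OC.Cc1ccc(cc1)S(=O)(=O)[O-] | intermediate
14 | N‑protonated 15 as its p‑toluenesulfonate | CCCCCC([N+](=O)[O-])C[C@H]1C=CC[C@H](CC(=O)NCCCC(OC)OC)[NH2+]1.Cc1ccc(cc1)S(=O)(=O)[O-] | intermediate
15 | N‑(4,4‑dimethoxybutyl)‑2‑[(2R,6S)‑6‑(2‑nitroheptyl)‑1,2,3,6‑tetrahydropyridin‑2‑yl]acetamide (2,6‑trans) | CCCCCC([N+](=O)[O-])C[C@H]1C=CC[C@H](CC(=O)NCCCC(OC)OC)N1 | intermediate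
16 | tert‑butyl (3‑oxopropyl)carbamate | O=CCCNC(=O)OC(C)(C)C | starting material
17 | iminium acetate from 15 and 16 (N=CH–CH2CH2NHBoc) | CCCCCC([N+](=O)[O-])C[C@H]1C=CC[C@H](CC(=O)NCCCC(OC)OC)[N+]1=CCCNC(=O)OC(C)(C)C.CC(=O)[O-] | intermediate
18 | tert‑butyl N‑{3‑[(2R,6S)‑2‑{2‑[(4,4‑dimethoxybutyl)amino]‑2‑oxoethyl}‑6‑(2‑nitroheptyl)‑3,6‑dihydropyridin‑1(2H)‑yl]propyl}carbamate | CCCCCC([N+](=O)[O-])C[C@H]1C=CC[C@H](CC(=O)NCCCC(OC)OC)N1CCCNC(=O)OC(C)(C)C | intermediate
19 | 2‑[(2R,6S)‑1‑(3‑aminopropyl)‑6‑(2‑nitroheptyl)‑1,2,3,6‑tetrahydropyridin‑2‑yl]‑N‑(4‑oxobutyl)acetamide (drawn as free base; present as its hydrochloride) | CCCCCC([N+](=O)[O-])C[C@H]1C=CC[C@H](CC(=O)NCCCC=O)N1CCCN | intermediate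
20 | (13R,17S)‑17‑(2‑nitroheptyl)‑1,5,10‑triazabicyclo[11.4.0]heptadeca‑5,15‑dien‑11‑one | CCCCCC([N+](=O)[O-])C[C@H]1C=CC[C@@H]2CC(=O)NCCCC=NCCCN21 | intermediate
21 | (13R,17S)‑17‑(2‑nitroheptyl)‑1,5,10‑triazabicyclo[11.4.0]heptadec‑15‑en‑11‑one | CCCCCC([N+](=O)[O-])C[C@H]1C=CC[C@@H]2CC(=O)NCCCCNCCCN21 | intermediate
22 | sodium nitronate of 21 | CCCCCC(=[N+]([O-])[O-])C[C@H]1C=CC[C@@H]2CC(=O)NCCCCNCCCN21.[Na+] | intermediate
23 | oxime of 25 (side‑chain C=N–OH) | CCCCCC(=NO)C[C@H]1C=CC[C@@H]2CC(=O)NCCCCNCCCN21 | intermediate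
24 | ketimine of 25 (side‑chain C=NH) | CCCCCC(=N)C[C@H]1C=CC[C@@H]2CC(=O)NCCCCNCCCN21 | intermediate
25 | (13R,17S)‑17‑(2‑oxoheptyl)‑1,5,10‑triazabicyclo[11.4.0]heptadec‑15‑en‑11‑one (CNP0183222.1) | CCCCCC(=O)C[C@H]1C=CC[C@@H]2CC(=O)NCCCCNCCCN21 | target

**Totals**
Total step count: 9. Longest linear sequence: 7 steps (3 → 9 from compound 5, or 1, 2, 5 → 9 from compound 1).

**Steps most likely to fail (in step order; step 8 is the riskiest)**

Step 1. The primary nitroalkane can be allylated twice, and 1,2‑addition or O‑allylation can compete with the wanted 1,4‑C‑alkylation. Fallback, setting out from 1: Pd(PPh3)4‑catalysed allylation of 1 with allyl methyl carbonate, which has no regiochemical ambiguity, gives 4‑nitronon‑1‑ene F1. Cross‑metathesis of F1 with excess (Z)‑but‑2‑ene‑1,4‑diol (Hoveyda–Grubbs II, CH2Cl2, 40 °C) then installs the (E)‑allylic alcohol and returns to the route at 3.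

Step 7. The ring nitrogen of 15 is flanked by two tertiary carbons, so iminium formation may be slow and the β‑carbamoyl aldehyde 16 can eliminate instead. Fallback, setting out from 15: replace the iminium route by direct SN2 N‑alkylation with commercial tert‑butyl (3‑bromopropyl)carbamate (NaI, i‑Pr2NEt, MeCN, 60 °C; the base is too weak to form the nitronate). This gives 18 directly and returns to the route there.

Step 8. The N‑acyl‑4‑aminobutanal 19 sits largely as its cyclic N‑acyl hemiaminal and can oligomerise or be over‑reduced, so the 13‑membered ring closure is the least certain step. Fallback, setting out from 15 and replacing steps 7 and 8: reductive amination of 15 with 3‑azidopropanal F2 (from acrolein, NaN3 and AcOH) gives N‑(4,4‑dimethoxybutyl)‑2‑[(2R,6S)‑1‑(3‑azidopropyl)‑6‑(2‑nitroheptyl)‑1,2,3,6‑tetrahydropyridin‑2‑yl]acetamide F3. Mild acetal hydrolysis (aq. AcOH–THF) gives the azido aldehyde F4. PPh3 in toluene at high dilution converts F4 into the iminophosphorane F5, which closes by intramolecular aza‑Wittig reaction to the macrocyclic imine 20 under neutral, anhydrous conditions. NaBH4 in MeOH in the same flask reduces 20, and the fallback returns to the route at 21.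

**Further compounds**
F1 | step 1 | 4‑nitronon‑1‑ene | CCCCCC([N+](=O)[O-])CC=C
F0 | step 7 | none | none
F2 | step 8 | 3‑azidopropanal | [N-]=[N+]=NCCC=O
F3 | step 8 | N‑(4,4‑dimethoxybutyl)‑2‑[(2R,6S)‑1‑(3‑azidopropyl)‑6‑(2‑nitroheptyl)‑1,2,3,6‑tetrahydropyridin‑2‑yl]acetamide | CCCCCC([N+](=O)[O-])C[C@H]1C=CC[C@H](CC(=O)NCCCC(OC)OC)N1CCCN=[N+]=[N-]
F4 | step 8 | 2‑[(2R,6S)‑1‑(3‑azidopropyl)‑6‑(2‑nitroheptyl)‑1,2,3,6‑tetrahydropyridin‑2‑yl]‑N‑(4‑oxobutyl)acetamide | CCCCCC([N+](=O)[O-])C[C@H]1C=CC[C@H](CC(=O)NCCCC=O)N1CCCN=[N+]=[N-]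
F5 | step 8 | P,P,P‑triphenyl iminophosphorane of F4 (N=PPh3 in place of N3) | CCCCCC([N+](=O)[O-])C[C@H]1C=CC[C@H](CC(=O)NCCCC=O)N1CCCN=P(c1ccccc1)(c1ccccc1)c1ccccc1
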